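# Proposed synthesis of CNP0233274.1 (23) by a benzylic zinc / 3-bromopyranone Negishi coupling

## Analysis of the target

The target 23 is two rings joined through one methylene group: ring A, a fully substituted benzene of the acylphloroglucinol monomethyl ether type, and ring B, a 4-hydroxy-2H-pyran-2-one with a 5-methyl and a 6-ethyl group. Around ring A the substituents follow in a fixed order, C1 the bridge CH2, C2 OH, C3 prenyl, C4 OH, C5 the 2-methylbutanoyl group and C6 OMe, so the prenyl group lies between the two hydroxyls while the acyl group and the bridge each lie between a hydroxyl and the methoxy group. The only stereocentre is C2 of the acyl chain, of R configuration; it has no partner, so only its absolute configuration has to be secured, but it is α to an aryl ketone and can be lost by enolisation under strong base, strong acid or Lewis-acid acylation conditions. The sensitive groups are the prenyl olefin next to two phenols (acid can close it to a chroman), the electron-rich phenol and enolic pyranone (oxidation, ambident alkylation), and the bridge itself, which can re-ionise when the flanking oxygens are free. Two things make the synthesis hard: the regiochemistry of the hexasubstituted ring A and the union of the two halves. The bridge carbon links pyranone C3 and ring A C1, both enol-type, nucleophilic carbons, so joining them with a one-carbon electrophile is a like-polarity problem that gives symmetrical dimers of each half beside the mixed product. The strategy rests on this bridge: the CH2 is attached to ring A first and made the nucleophile as a benzylic zinc reagent, and pyranone C3 is made the electrophile as its bromide, so that only the crossed C3–CH2 bond can form.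

## Retrosynthetic reasoning

**23 to 22.** The three acidic hydroxyls of 23 (two phenols, one enol) are traced back to methoxymethyl ethers in 22. An acetal is chosen because it survives organolithium and organozinc chemistry, directs ortho-lithiation on ring A, and leaves under dilute acid at room temperature. That is mild enough for the prenyl group and the stereocentre. The forward step only has to cleave three acetals at once.

**22 to 21 and 6.** The bond between pyranone C3 and the bridge CH2 is cut. Cutting on the other side of the bridge would require a metalated methyl group on pyranone C3, which has a leaving group in the vinylogous β-position, and a metalated or halogenated hexasubstituted arene. Cutting at C3 gives a benzylic zinc chloride 21, which has no such weakness, and the bromide 6, in which C3 is an alkenyl bromide activated by the lactone carbonyl. The gain is full convergence and a union under neutral, base-free conditions with reversed polarity on both sides. The forward reaction must form a C(sp2)–C(sp3) bond between two crowded centres without touching the ketone or the stereocentre.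

**21 to 20 to 19.** The C–Zn bond is traced to a C–Cl bond (insertion of zinc metal), and the C–Cl bond to a C–N bond in the benzylic dimethylamine 19. The amine is chosen as the carrier of the bridge carbon because it is inert to alkyllithiums, unlike a halide or a carbonyl group. It can also be exchanged for chloride without acid by a chloroformate-induced dealkylation. This keeps the labile trioxygenated benzylic chloride 20 out of the route until the step before it is used.

**19 to 14 and 17.** The aryl–carbonyl bond is cut. The acyl group arrives as the Weinreb amide 17, made from the acid 15, and is attacked by the aryllithium formed at the last ring hydrogen of 14. This brings the stereocentre in from an enantiopure acid. It also avoids a Lewis-acid acylation with a branched acid chloride, where ketene formation and enolisation of the chelated product threaten the configuration. The ketone is introduced last among the ring substituents because it would not survive a later lithiation.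

**14 to 11 and 12.** The aryl–CH2 bond is cut. The two free ring positions of 11 are equivalent by symmetry and each lies between an acetal oxygen and the methoxy group. Lithiation followed by capture with the iminium salt 12 places the one-carbon unit without any regiochemical question.

**11 to 8 and 9; 8 to 7.** The aryl–prenyl bond is cut. In 8 the carbon between the two acetal oxygens is the best-directed site, so lithiation and alkylation with 9 put the prenyl group exactly where the target needs it. The prenyl group is installed first because this is the one position that differs from the other two. The ether 8 comes from commercial 7 by double protection.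

**6 to 5 to 4 to 2 and 3; 2 to 1.** The C3–Br bond and the 4-O-acetal are removed in turn to give the parent pyranone 4. Its ring is cut at C4–C5 and O1–C2 into the silyl enol ether 2 and the three-carbon diacid chloride 3. The enol ether 2 comes from the symmetrical ketone 1, whose α-carbon becomes C5 with its methyl and whose carbonyl carbon becomes C6 with its ethyl. Making ring B on this small scaffold puts the harsh acylation chemistry where nothing sensitive is present.

## Alternatives that were turned down

**Alternative 1: ring A built by Danheiser benzannulation.**
- Disconnection: ring A itself is taken apart into the cyclobutenone 2-({[tert-butyl(dimethyl)silyl]oxy}methyl)-3-methoxycyclobut-2-en-1-one (A2) and the siloxyalkyne [(5-methylhex-4-en-1-yn-1-yl)oxy]tri(propan-2-yl)silane (A3).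
- Forward key step: on heating, A2 opens to a vinylketene, which adds to A3 in a [2+2] sense. The new vinylcyclobutenone opens again, and the dienylketene closes by 6π electrocyclisation to the phenol 4-({[tert-butyl(dimethyl)silyl]oxy}methyl)-5-methoxy-2-(3-methylbut-2-enyl)-3-{[tri(propan-2-yl)silyl]oxy}phenol (A1).
- For: the position of every substituent is fixed by the connectivity of the two partners. On regiochemical certainty this is stronger than the chosen route, which at step 6 relies on acetal oxygens directing better than a methoxy group.
- Against: neither A2 nor A3 is commercial, and each needs several steps. A1 still lacks the acyl group, so a branched, enantiopure acyl group must afterwards be placed between a free phenol and the methoxy group. That means either a Lewis-acid acylation (risk to the stereocentre, the silyl ethers and the prenyl group) or reprotection and a directed lithiation, which is what the chosen route does anyway. The two oxygens that A1 differentiates both end as free hydroxyls, so the differentiation buys nothing. The bridge to ring B is not addressed at all.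
- Comparison: the chosen strategy builds the same substitution pattern from a commercial arene in three lithiation steps and keeps the risk in one late coupling. Alternative 1 is longer and leaves the like-polarity union unsolved.

**Alternative 2: enzymatic prenylation between the hydroxyls.**
- Disconnection: the aryl C3–prenyl bond of (2R)-1-[2,4-dihydroxy-6-methoxy-3-(3-methylbut-2-enyl)phenyl]-2-methylbutan-1-one (A4).
- Forward key step: an aromatic prenyltransferase transfers the dimethylallyl group of dimethylallyl diphosphate (A6) to the unprenylated ketone (2R)-1-(2,4-dihydroxy-6-methoxyphenyl)-2-methylbutan-1-one (A5).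
- For: no protecting groups, water at neutral pH, and no threat to the stereocentre. For the prenylation alone it is more step-economic and milder than lithiation of a protected arene, so on that point it is stronger.
- Against: A5 has two nucleophilic ring carbons, one between the two hydroxyls and one between a hydroxyl and the methoxy group. Which one an enzyme serves depends on substrate binding and cannot be argued from the structure of an O-methylated, 2-methylbutanoyl substrate. A5 would have to come from 7 and 15 by a Friedel–Crafts-type acylation, which gives regioisomers and endangers the configuration. The step needs an expressed enzyme and stoichiometric A6. A4 has free phenols, so the bridge could only be added with a one-carbon electrophile, which is the dimer-forming union the chosen strategy is designed to avoid.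
- Comparison: the chosen strategy pays with protection steps but gets the prenyl position from a directing-group argument and symmetry, and it solves the bridge.

**Alternative 3: ring B closed last on an arylmethylmalonyl dichloride.**
- Disconnection: pyranone bonds C4–C5 and O1–C2, with the bridge already in place in the diacid chloride 2-{[2,4-diacetoxy-6-methoxy-3-(3-methylbut-2-enyl)-5-[(2R)-2-methylbutanoyl]phenyl]methyl}propanedioyl dichloride (A8).
- Forward key step: the silyl enol ether 2 is C-acylated and then O-acylated by A8, which closes ring B and gives the diacetate of the target (A7).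
- For: the annulation is the same reaction type as step 2 of the chosen route, and the bridge C–C bond would be made by alkylation of a malonate, which is more certain than a hindered cross-coupling. No transition metal is needed. On the reliability of the bridge-forming bond it is stronger.
- Against: A8 must carry the prenyl olefin, the enolisable ketone with its stereocentre and two aryl esters through formation of a diacid chloride, with HCl present. Monosubstituted malonyl dichlorides lose HCl to chlorocarbonyl ketenes, which can add to the trisubstituted olefin or acylate the ketone enol. The annulation itself releases HCl and a silyl chloride. Acetals cannot be used, hence the acetates, and these must be cleaved from A7 by base next to the epimerisable centre. The route is linear and sends its most valuable intermediate into its harshest step.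
- Comparison: the chosen strategy carries out the same annulation on a five-carbon ketone, where harshness costs nothing, and joins the finished halves under neutral conditions.

Key step: step 12

## Route

Assumption: (2R)-2-methylbutanoic acid (15) of high enantiomeric purity is taken as purchasable. Compound 2 is used as the mixture of double-bond isomers, because its geometry disappears in step 2.

Step 1
Reactants: 1 pentan-3-one
Product: 2 trimethyl[(pent-2-en-3-yl)oxy]silane
Conditions: TMSCl, Et3N, DMF, 80 °C; distillation
Reagents that add atoms: chlorotrimethylsilane, C[Si](C)(C)Cl
Why: Enol silylation of a symmetrical ketone under amine base; 1 has only one kind of α-position, so no regiochemical question arises.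

Step 2
Reactants: 2 trimethyl[(pent-2-en-3-yl)oxy]silane; 3 malonyl dichloride
Product: 4 6-ethyl-4-hydroxy-5-methyl-2H-pyran-2-one
Conditions: Et2O, −78 °C to 25 °C
Reagents that add atoms: none
Why: Pyranone annulation of a silyl enol ether with malonyl dichloride: the enol carbon is C-acylated by one acid chloride with loss of the silyl group, the enol oxygen of the adduct is acylated by the second to close the lactone, and tautomerisation gives the 4-hydroxy-2-pyranone. The α-carbon of 1 becomes C5 (methyl) and its carbonyl carbon becomes C6 (ethyl).

Step 3
Reactants: 4 6-ethyl-4-hydroxy-5-methyl-2H-pyran-2-one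
Product: 5 3-bromo-6-ethyl-4-hydroxy-5-methyl-2H-pyran-2-one
Conditions: NBS, MeCN, 0 °C to 25 °C, dark
Reagents that add atoms: N-bromosuccinimide, O=C1CCC(=O)N1Br
Why: Electrophilic bromination at C3, the only free enol carbon of the vinylogous acid; without light or initiator the alkyl groups on C5 and C6 should not be touched.

Step 4
Reactants: 5 3-bromo-6-ethyl-4-hydroxy-5-methyl-2H-pyran-2-one
Product: 6 3-bromo-6-ethyl-4-(methoxymethoxy)-5-methyl-2H-pyran-2-one
Conditions: MOMCl, iPr2NEt, CH2Cl2, 0 °C to 25 °C
Reagents that add atoms: chloromethyl methyl ether, COCCl
Why: O-alkylation of the vinylogous acid with a hard alkoxymethyl chloride and a hindered amine should give the 4-alkoxy-2-pyranone, which keeps the conjugated lactone, rather than the 2-alkoxy-4-pyranone. The ether masks the acidic hydroxyl that would otherwise protonate the zinc reagent in step 12.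

Step 5
Reactants: 7 5-methoxybenzene-1,3-diol
Product: 8 1-methoxy-3,5-bis(methoxymethoxy)benzene
Conditions: MOMCl, iPr2NEt, CH2Cl2, 0 °C to 25 °C
Reagents that add atoms: chloromethyl methyl ether, COCCl
Why: Double O-alkylation of the phenols; the methoxymethyl ethers are stable to organolithiums and serve as directing groups for the three metalations that follow.

Step 6
Reactants: 8 1-methoxy-3,5-bis(methoxymethoxy)benzene; 9 1-bromo-3-methylbut-2-ene
Product: 11 5-methoxy-1,3-bis(methoxymethoxy)-2-(3-methylbut-2-en-1-yl)benzene, via aryllithium 10 (not isolated)
Conditions: n-BuLi, THF, 0 °C; then 9, −78 °C to 25 °C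
Reagents that add atoms: n-butyllithium, [Li]CCCC (supplies the lithium of 10 only)
Why: Directed ortho-metalation: the carbon between the two methoxymethoxy groups is flanked by two chelating acetal oxygens, which direct more strongly than methoxy, so lithiation should occur there and not next to OMe. SN2 alkylation of 10 at the primary carbon of 9 then gives the prenyl arene, which is again mirror-symmetric.

Step 7
Reactants: 11 5-methoxy-1,3-bis(methoxymethoxy)-2-(3-methylbut-2-en-1-yl)benzene; 12 N,N-dimethylmethaniminium iodide (Eschenmoser's salt)
Product: 14 1-[6-methoxy-2,4-bis(methoxymethoxy)-3-(3-methylbut-2-en-1-yl)phenyl]-N,N-dimethylmethanamine, via aryllithium 13 (not isolated)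
Conditions: n-BuLi, THF, 0 °C; then 12, −78 °C to 25 °C
Reagents that add atoms: n-butyllithium, [Li]CCCC (supplies the lithium of 13 only)
Why: Directed ortho-metalation at one of the two equivalent ring positions, each flanked by OMOM and OMe, followed by Mannich-type capture of 13 by the preformed iminium salt. Ring metalation assisted by two ortho oxygens is expected to be faster than proton removal from the prenyl CH2, and the dimethylaminomethyl group is inert to the next lithiation and is a latent benzylic chloride.

Step 8
Reactants: 15 (2R)-2-methylbutanoic acid
Product: 17 (2R)-N-methoxy-N,2-dimethylbutanamide, via acyl imidazole 16 (not isolated)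
Conditions: CDI, CH2Cl2, 0 °C to 25 °C; then MeNHOMe·HCl, 25 °C
Reagents that add atoms: 1,1'-carbonyldiimidazole, O=C(n1ccnc1)n1ccnc1 (imidazolyl group of 16 only); N,O-dimethylhydroxylamine hydrochloride, CNOC.Cl
Why: Weinreb amide formation by activation of the acid as the acyl imidazole and aminolysis; no strong base and no ketene-forming conditions are used, so the R stereocentre should be retained.

Step 9
Reactants: 14 1-[6-methoxy-2,4-bis(methoxymethoxy)-3-(3-methylbut-2-en-1-yl)phenyl]-N,N-dimethylmethanamine; 17 (2R)-N-methoxy-N,2-dimethylbutanamide
Product: 19 (2R)-1-{3-[(dimethylamino)methyl]-2-methoxy-4,6-bis(methoxymethoxy)-5-(3-methylbut-2-en-1-yl)phenyl}-2-methylbutan-1-one, via aryllithium 18 (not isolated)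
Conditions: n-BuLi, THF, 0 °C; then 17, −78 °C to 0 °C; aq. NH4Cl
Reagents that add atoms: n-butyllithium, [Li]CCCC (supplies the lithium of 18 only)
Why: Directed ortho-metalation at the last ring hydrogen (between OMOM and OMe) and Weinreb ketone synthesis. The chelated tetrahedral adduct prevents over-addition and keeps the carbonyl masked until the buffered quench, so the R stereocentre brought in with 17 is never exposed to base as a ketone.

Step 10
Reactants: 19 (2R)-1-{3-[(dimethylamino)methyl]-2-methoxy-4,6-bis(methoxymethoxy)-5-(3-methylbut-2-en-1-yl)phenyl}-2-methylbutan-1-one
Product: 20 (2R)-1-[3-(chloromethyl)-2-methoxy-4,6-bis(methoxymethoxy)-5-(3-methylbut-2-en-1-yl)phenyl]-2-methylbutan-1-one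
Conditions: ClCO2Et, THF, 0 °C to 25 °C; volatiles removed, crude used at once
Reagents that add atoms: ethyl chloroformate, CCOC(=O)Cl (supplies the chlorine)
Why: von Braun-type dealkylation: N-acylation gives an acylammonium ion, and chloride displaces it at the electron-rich benzylic carbon far faster than at N-methyl, giving the chloride and a neutral carbamate. No acid is formed, so the acetals, the prenyl group and the stereocentre should be safe; the product is not purified because a 2,4,6-trioxygenated benzylic chloride ionises easily.

Step 11
Reactants: 20 (2R)-1-[3-(chloromethyl)-2-methoxy-4,6-bis(methoxymethoxy)-5-(3-methylbut-2-en-1-yl)phenyl]-2-methylbutan-1-one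
Product: 21 {[2-methoxy-4,6-bis(methoxymethoxy)-5-(3-methylbut-2-en-1-yl)-3-[(2R)-2-methylbutanoyl]phenyl]methyl}zinc chloride
Conditions: Zn dust (activated with BrCH2CH2Br and TMSCl), LiCl, THF, 0 °C to 25 °C; cannula filtration; used as the THF solution
Reagents that add atoms: zinc, [Zn]
Why: Direct insertion of zinc metal into the benzylic C–Cl bond, accelerated by LiCl, which takes the organozinc into solution as it forms. Benzylic zinc chlorides tolerate aryl ketones, acetals and olefins, and the ketone here is hindered and meta to the reacting carbon.

Step 12
Reactants: 21 {[2-methoxy-4,6-bis(methoxymethoxy)-5-(3-methylbut-2-en-1-yl)-3-[(2R)-2-methylbutanoyl]phenyl]methyl}zinc chloride; 6 3-bromo-6-ethyl-4-(methoxymethoxy)-5-methyl-2H-pyran-2-one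
Product: 22 6-ethyl-3-{[2-methoxy-4,6-bis(methoxymethoxy)-5-(3-methylbut-2-en-1-yl)-3-[(2R)-2-methylbutanoyl]phenyl]methyl}-4-(methoxymethoxy)-5-methyl-2H-pyran-2-one
Conditions: Pd(OAc)2 (2 mol%), SPhos (4 mol%), THF, 25 °C; 21 (1.3 equiv) added slowly to 6
Reagents that add atoms: none
Why: A small part of 21 reduces Pd(OAc)2 to zerovalent palladium, which with the biaryl phosphine SPhos adds oxidatively into the C3–Br bond of 6, an alkenyl bromide activated by the lactone carbonyl; the benzyl group then passes from zinc to divalent palladium, and reductive elimination forms the C3–CH2 bond. The closest known reaction type is the Negishi coupling of functionalised benzylic zinc chlorides with alkenyl and heteroaryl bromides under Pd(OAc)2/SPhos, together with palladium-catalysed couplings at C3 of 3-bromo-4-alkoxy-2-pyranones. No ring closes and no stereocentre is made; the existing one should be spared because the medium contains no base and the zinc reagent is too weakly basic to enolise the ketone. The step needs cross-coupling to outrun homocoupling of 21 and its addition to a carbonyl group. Slow addition keeps 21 dilute, and the bulky, electron-rich phosphine speeds oxidative addition and reductive elimination at the two crowded carbons. The ketone is twisted out of the ring plane between two ortho substituents, and the pyranone carbonyl is an electron-rich vinylogous carbonate of low electrophilicity. The benzyl–palladium intermediate has no β-hydrogen on an sp3 carbon, so β-hydride elimination cannot compete, and since the bridge carbon is the nucleophile and C3 the electrophile, neither half can form a methylene-bridged dimer.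

Step 13
Reactants: 22 6-ethyl-3-{[2-methoxy-4,6-bis(methoxymethoxy)-5-(3-methylbut-2-en-1-yl)-3-[(2R)-2-methylbutanoyl]phenyl]methyl}-4-(methoxymethoxy)-5-methyl-2H-pyran-2-one
Product: 23 6-ethyl-4-hydroxy-3-{[2,4-dihydroxy-6-methoxy-3-(3-methylbut-2-en-1-yl)-5-[(2R)-2-methylbutanoyl]phenyl]methyl}-5-methyl-2H-pyran-2-one (CNP0233274.1)
Conditions: 3 M aq. HCl, MeOH, 25 °C
Reagents that add atoms: none
Why: Acid-catalysed transacetalisation of the three methoxymethyl ethers to the solvent; the vinylogous ester acetal on ring B and the twisted aryl acetals on ring A cleave readily. Dilute acid at room temperature is not expected to cyclise the prenyl group onto a phenol or to enolise the hindered ketone, so the R configuration should be kept.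

## Compound list

1 | pentan-3-one | CCC(=O)CC | starting material
2 | trimethyl[(pent-2-en-3-yl)oxy]silane (mixture of E and Z) | CC=C(CC)O[Si](C)(C)C | intermediate
3 | malonyl dichloride (propanedioyl dichloride) | O=C(Cl)CC(=O)Cl | starting material
4 | 6-ethyl-4-hydroxy-5-methyl-2H-pyran-2-one | CCc1oc(=O)cc(O)c1C | intermediate
5 | 3-bromo-6-ethyl-4-hydroxy-5-methyl-2H-pyran-2-one | CCc1oc(=O)c(Br)c(O)c1C | intermediate
6 | 3-bromo-6-ethyl-4-(methoxymethoxy)-5-methyl-2H-pyran-2-one | CCc1oc(=O)c(Br)c(OCOC)c1C | intermediate
7 | 5-methoxybenzene-1,3-diol (5-methoxyresorcinol) | COc1cc(O)cc(O)c1 | starting material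
8 | 1-methoxy-3,5-bis(methoxymethoxy)benzene | COCOc1cc(OC)cc(OCOC)c1 | intermediate
9 | 1-bromo-3-methylbut-2-ene (prenyl bromide) | CC(C)=CCBr | starting material
10 | [4-methoxy-2,6-bis(methoxymethoxy)phenyl]lithium | [Li]c1c(OCOC)cc(OC)cc1OCOC | intermediate
11 | 5-methoxy-1,3-bis(methoxymethoxy)-2-(3-methylbut-2-en-1-yl)benzene | COCOc1cc(OC)cc(OCOC)c1CC=C(C)C | intermediate
12 | N,N-dimethylmethaniminium iodide (Eschenmoser's salt) | C=[N+](C)C.[I-] | starting material
13 | [6-methoxy-2,4-bis(methoxymethoxy)-3-(3-methylbut-2-en-1-yl)phenyl]lithium | [Li]c1c(OC)cc(OCOC)c(CC=C(C)C)c1OCOC | intermediate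
14 | 1-[6-methoxy-2,4-bis(methoxymethoxy)-3-(3-methylbut-2-en-1-yl)phenyl]-N,N-dimethylmethanamine | CN(C)Cc1c(OC)cc(OCOC)c(CC=C(C)C)c1OCOC | intermediate
15 | (2R)-2-methylbutanoic acid | CC[C@@H](C)C(=O)O | starting material
16 | (2R)-1-(1H-imidazol-1-yl)-2-methylbutan-1-one | CC[C@@H](C)C(=O)n1ccnc1 | intermediate
17 | (2R)-N-methoxy-N,2-dimethylbutanamide | CC[C@@H](C)C(=O)N(C)OC | intermediate
18 | {3-[(dimethylamino)methyl]-2-methoxy-4,6-bis(methoxymethoxy)-5-(3-methylbut-2-en-1-yl)phenyl}lithium | [Li]c1c(OC)c(CN(C)C)c(OCOC)c(CC=C(C)C)c1OCOC | intermediate
19 | (2R)-1-{3-[(dimethylamino)methyl]-2-methoxy-4,6-bis(methoxymethoxy)-5-(3-methylbut-2-en-1-yl)phenyl}-2-methylbutan-1-one | CC[C@@H](C)C(=O)c1c(OC)c(CN(C)C)c(OCOC)c(CC=C(C)C)c1OCOC | intermediate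
20 | (2R)-1-[3-(chloromethyl)-2-methoxy-4,6-bis(methoxymethoxy)-5-(3-methylbut-2-en-1-yl)phenyl]-2-methylbutan-1-one | CC[C@@H](C)C(=O)c1c(OC)c(CCl)c(OCOC)c(CC=C(C)C)c1OCOC | intermediate
21 | {[2-methoxy-4,6-bis(methoxymethoxy)-5-(3-methylbut-2-en-1-yl)-3-[(2R)-2-methylbutanoyl]phenyl]methyl}zinc chloride | CC[C@@H](C)C(=O)c1c(OC)c(C[Zn]Cl)c(OCOC)c(CC=C(C)C)c1OCOC | intermediate
22 | 6-ethyl-3-{[2-methoxy-4,6-bis(methoxymethoxy)-5-(3-methylbut-2-en-1-yl)-3-[(2R)-2-methylbutanoyl]phenyl]methyl}-4-(methoxymethoxy)-5-methyl-2H-pyran-2-one | CCc1oc(=O)c(Cc2c(OCOC)c(CC=C(C)C)c(OCOC)c(C(=O)[C@H](C)CC)c2OC)c(OCOC)c1C | intermediate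
23 | 6-ethyl-4-hydroxy-3-{[2,4-dihydroxy-6-methoxy-3-(3-methylbut-2-en-1-yl)-5-[(2R)-2-methylbutanoyl]phenyl]methyl}-5-methyl-2H-pyran-2-one | CCc1oc(=O)c(Cc2c(O)c(CC=C(C)C)c(O)c(C(=O)[C@H](C)CC)c2OC)c(O)c1C | target

## Step count and risk

Total step count: 13. Longest linear sequence: 8 steps (steps 5, 6, 7, 9, 10, 11, 12 and 13, from 7). Ring B takes steps 1 to 4 and the amide 17 takes step 8; both join the main line.

**Step 12 (key step).** The most likely failure is slow oxidative addition into the C3–Br bond, which is enriched by the neighbouring 4-alkoxy group and flanked on both sides, so that 21 is used up by homocoupling to the bibenzyl or by protodezincation. The fallback gives up the reversed polarity and forms the bridge by reductive Knoevenagel alkylation. It sets out from 20 and 4. The chloride 20 is oxidised with N-methylmorpholine N-oxide in MeCN to 2-methoxy-4,6-bis(methoxymethoxy)-5-(3-methylbut-2-en-1-yl)-3-[(2R)-2-methylbutanoyl]benzaldehyde (F1). The aldehyde F1 is condensed with the pyranone 4 in the presence of Hantzsch ester and catalytic proline, so that the alkylidene intermediate is reduced as it forms and cannot take up a second pyranone. This should give 6-ethyl-4-hydroxy-3-{[2-methoxy-4,6-bis(methoxymethoxy)-5-(3-methylbut-2-en-1-yl)-3-[(2R)-2-methylbutanoyl]phenyl]methyl}-5-methyl-2H-pyran-2-one (F2). Acid methanolysis of F2 under the conditions of step 13 comes back to the route at 23.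

**Step 11.** The most likely failure is Wurtz-type dimerisation during insertion, because the electron-rich benzylic chloride is a very good electrophile toward the zinc reagent already formed and also ionises easily. The fallback avoids a preformed organometallic. It sets out from 20 and couples it directly with the bromide 6 in a nickel-catalysed reductive cross-electrophile coupling (NiBr2(dme), 4,4'-di-tert-butyl-2,2'-bipyridine, manganese powder, DMA, 25 °C), in which the benzylic partner is activated only at the catalyst. It comes back to the route at 22. No new compound is made on the way, so its entry is F0.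

**Step 9.** The most likely failure is sluggish attack of the doubly ortho-substituted aryllithium 18 on the α-branched amide. Then 18 would act as a base on 17 (α-deprotonation or loss of the N-methoxy group), and 14 would be recovered. The fallback replaces acyl substitution by addition and oxidation. It sets out from 14 and 17. The amide 17 is reduced with LiAlH4 in THF at −78 °C to (2R)-2-methylbutanal (F3), which is used at once in solution because it is configurationally labile. The aldehyde F3 is added at −78 °C to 18, generated from 14 as in step 9. This should give the alcohol (2R)-1-{3-[(dimethylamino)methyl]-2-methoxy-4,6-bis(methoxymethoxy)-5-(3-methylbut-2-en-1-yl)phenyl}-2-methylbutan-1-ol (F4). The alcohol F4 is expected as a mixture of the two carbinol epimers, which does not matter because that centre is removed again. Oxidation of F4 with Dess–Martin periodinane buffered with NaHCO3 comes back to the route at 19.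

**Step 7.** The most likely failure is competing deprotonation of the prenyl CH2, which is both benzylic and allylic and lies between two directing acetal groups. The fallback makes the aryllithium by halogen–metal exchange instead of deprotonation. It sets out from 11, whose very electron-rich ring should be brominated by N-bromosuccinimide (1 equiv, MeCN, −40 °C) faster than the olefin reacts. The two free ring positions are equivalent, so a single bromide is expected, 2-bromo-1-methoxy-3,5-bis(methoxymethoxy)-4-(3-methylbut-2-en-1-yl)benzene (F5). Bromine–lithium exchange on F5 with n-BuLi in THF at −78 °C is much faster than any deprotonation and comes back to the route at 13, which is quenched with 12 as in step 7.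

## Further compounds

F1 | step 12 | 2-methoxy-4,6-bis(methoxymethoxy)-5-(3-methylbut-2-en-1-yl)-3-[(2R)-2-methylbutanoyl]benzaldehyde | CC[C@@H](C)C(=O)c1c(OC)c(C=O)c(OCOC)c(CC=C(C)C)c1OCOC
F2 | step 12 | 6-ethyl-4-hydroxy-3-{[2-methoxy-4,6-bis(methoxymethoxy)-5-(3-methylbut-2-en-1-yl)-3-[(2R)-2-methylbutanoyl]phenyl]methyl}-5-methyl-2H-pyran-2-one | CCc1oc(=O)c(Cc2c(OCOC)c(CC=C(C)C)c(OCOC)c(C(=O)[C@H](C)CC)c2OC)c(O)c1C
F0 | step 11 | none | none
F3 | step 9 | (2R)-2-methylbutanal | CC[C@@H](C)C=O
F4 | step 9 | (2R)-1-{3-[(dimethylamino)methyl]-2-methoxy-4,6-bis(methoxymethoxy)-5-(3-methylbut-2-en-1-yl)phenyl}-2-methylbutan-1-ol (both epimers at C1) | CC[C@@H](C)C(O)c1c(OC)c(CN(C)C)c(OCOC)c(CC=C(C)C)c1OCOC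
F5 | step 7 | 2-bromo-1-methoxy-3,5-bis(methoxymethoxy)-4-(3-methylbut-2-en-1-yl)benzene | COc1cc(OCOC)c(CC=C(C)C)c(OCOC)c1Br
A1 | alternative 1 | 4-({[tert-butyl(dimethyl)silyl]oxy}methyl)-5-methoxy-2-(3-methylbut-2-enyl)-3-{[tri(propan-2-yl)silyl]oxy}phenol | Oc1cc(OC)c(CO[Si](C)(C)C(C)(C)C)c(O[Si](C(C)C)(C(C)C)C(C)C)c1CC=C(C)C
A2 | alternative 1 | 2-({[tert-butyl(dimethyl)silyl]oxy}methyl)-3-methoxycyclobut-2-en-1-one | COC1=C(CO[Si](C)(C)C(C)(C)C)C(=O)C1
A3 | alternative 1 | [(5-methylhex-4-en-1-yn-1-yl)oxy]tri(propan-2-yl)silane | CC(C)=CCC#CO[Si](C(C)C)(C(C)C)C(C)C
A4 | alternative 2 | (2R)-1-[2,4-dihydroxy-6-methoxy-3-(3-methylbut-2-enyl)phenyl]-2-methylbutan-1-one | CC[C@@H](C)C(=O)c1c(O)c(CC=C(C)C)c(O)cc1OC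
A5 | alternative 2 | (2R)-1-(2,4-dihydroxy-6-methoxyphenyl)-2-methylbutan-1-one | CC[C@@H](C)C(=O)c1c(O)cc(O)cc1OC
A6 | alternative 2 | dimethylallyl diphosphate | CC(C)=CCOP(=O)(O)OP(=O)(O)O
A7 | alternative 3 | diacetate of the target at the two ring A hydroxyls | CCc1oc(=O)c(Cc2c(OC(C)=O)c(CC=C(C)C)c(OC(C)=O)c(C(=O)[C@H](C)CC)c2OC)c(O)c1C
A8 | alternative 3 | 2-{[2,4-diacetoxy-6-methoxy-3-(3-methylbut-2-enyl)-5-[(2R)-2-methylbutanoyl]phenyl]methyl}propanedioyl dichloride | CC[C@@H](C)C(=O)c1c(OC)c(CC(C(=O)Cl)C(=O)Cl)c(OC(C)=O)c(CC=C(C)C)c1OC(C)=O
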